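The constants are those of an exercise; what happens was integrated by code.

A closed, stirred vessel holds solid L over its solution, and the same charge is run on four temperature courses.

| setting | north | south-west | south-east | south |
|---|---|---|---|---|
| L | 2.0 mM | 2.0 mM | 2.0 mM | 2.0 mM |
| temperature | −20 °C | −5 °C |  | −35 °C |
| time | 20 s | 20 s | 20 s | 20 s |
| remark |  |  | at −35 °C until 4.0 s, from then on at −5 °C |  |

    L ⇌ Q, rate k1*(cs1 - [Q]) while solid is left; crystals form when [Q] > cs1 (cs1 = 1.0 mM, k1 = 0.220 s⁻¹)
    Q → Z (k2 = 8.72 × 10⁻⁴ s⁻¹, Ea2 = 74.0 kJ mol⁻¹)
    Z → E (k3 = 0.00859 s⁻¹, Ea3 = 67.0 kJ mol⁻¹)
    Z ⇌ J (K4 = 0.17, k4 = 0.0184 s⁻¹, Ea4 = 62.0 kJ mol⁻¹, ΔH4 = 4.00 kJ mol⁻¹)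
    Q + 2 Z → 3 Z (k5 = 51400 M⁻² s⁻¹, Ea5 = 12.0 kJ mol⁻¹)
    (constants at −20 °C)

- where a step has two of a species, its rate is k times that concentration squared, and two are used at each turn
- as a solid, counted per litre of solution: L
- the constants hold at −20 °C; other temperatures follow from the activation energies and enthalpies
- at the start none of L is in solution
- what has only dissolved of L counts as not reacted

* the flask that comes out highest in share of Z in all that became Z or E or J, or "all alike" when all lie within 1.5 percentage points (north / south-west / south-east / south / all alike)
* share of Z in all that became Z or E or J, north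
* share of Z in all that became Z or E or J, south-west
* share of Z in all that became Z or E or J, south-east
* share of Z in all that became Z or E or J, south

Turn the question round: for a flask at −5 °C to beat flask south, its Z must escape J and E better than Z does at −35 °C. Q climbs to its solubility of 1.0 mM with a time constant of 4.55 s, shorter than the reading time of 20 s, so Z receives a steady feed over a window of 15.5 s in flask south-west. Over that window the direct step of flask south-west makes 0.0963 mM of Z, less than the 0.297 mM at which the autocatalytic step would match it.

In flask south-west, Z and J relax towards each other at 0.601 s⁻¹, which is quick against the window. They therefore form one pool (a pre-equilibrium) with J/Z = 0.189. E is made from Z at 0.0510 s⁻¹, so the pool as a whole drains with a leak constant, the first-order rate constant of the pool into E, of 0.0429 s⁻¹. Integrating a steady feed against this leak leaves in the pool the fraction (one minus e to the minus x) over x, where x is the leak constant times the window. Dividing by one plus J/Z gives Z's share, 61.5 % for flask south-west. Flask south-east, whose feed counts from the change of temperature, has a window of 14.2 s and a share of 63.0 %.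

The equilibrium ratio puts 84.1 % of the pool in Z, an estimate for a pool at equilibrium and no bound. In flask south, J returns over 45.5 s, longer than the window, so forward losses are reckoned at 0.004035 s⁻¹ and give 96.9 %. On this equilibrium estimate, with the leak set aside, the opposite outcome needs J/Z at −5 °C below 0.0315, and flask south-west stands at 6.00 times that. Flask north, relaxing over 7.90 s, fits neither limit and stays unreckoned.

The forecast gives south, with 85.7 % for north, 60.7 % for south-west, 62.8 % for south-east and 97 % for south, holding that "The cold flask therefore keeps nearly all its Z".

The simulation gives south as highest, with 85.7 % for north, 60.7 % for south-west, 62.7 % for south-east and 96.9 % for south.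

The reckoned share for flask south-west stands 0.8 percentage points above its result. Flask south-east left until 80 s still holds Q at 48.4 % of the charge and solid L at 26.8 %. The same leak constant of 0.0429 s⁻¹ over its longer window of 74.1 s gives a share of 25.4 %. That flask reads 26.3 %, with E at 17.1 % of the charge.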